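**Plan**

1. Numbering used: C1 is the ring-fusion carbon of ring A (α-methylene lactone C1–C15(=C17H2)–C16(=O)–O–C14); the 14-membered carbocycle runs C1, C2, C3, C4(=C18H2), C5(OOH), C6, C7, C8, C9, C10, C11, C12(CH3), C13, C14; ring B is the butenolide C8=C9–C10–O–C19(=O).
2. Retrosynthesis: C5–OOH is cut by a Schenck ene reaction back to ovatodiolide. Then C8=C9 and O–C10 of ring B are cut together, which opens ring B and the carbocycle at once to a seco C9 aldehyde/C10 chloride carrying a C8 phosphono acid. Ring A is cut at C1–C14 and O–C16 into an enal (C9–C14) and a 2-carbomethoxy allylboronate (C1–C8, C15–C19), both chains coming from terminal alkynes.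
3. What makes the double cut possible: C10 is the γ-carbon of ring B and also a ring atom of the carbocycle next to C9. A C9 aldehyde with a leaving group on C10 is therefore a 1,2-dielectrophile for the O–C19–C8 unit of a phosphonoacetic acid.
4. Forward order: two chains → ring A (trans lactone) by allylboration/lactonisation → seco chloro aldehyde acid → 15-membered macrolactone, contracted in the same flask to the carbocycle plus ring B → photo-oxygenation.
5. Stereochemistry: both E alkenes come from syn carboalumination; C1/C14 (anti) from a chair allylboration with the chain cis to the ester, absolute sense from a chiral phosphoric acid; C10 from catalyst-controlled α-chlorination followed by SN2 inversion; C5 from attack of singlet oxygen on the exposed face of the macrocycle.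

Key step: step 13

Assumption: the sense of induction of the phosphoric acid (step 9) and of the imidazolidinone (step 12) is assigned by analogy with simple aldehydes; if either proves opposite, the enantiomeric catalyst is used.

Step 1
Reactants: 1 tert-butyldimethyl(pent-4-yn-1-yloxy)silane
Product: 4 (E)-6-(tert-butyldimethylsilyloxy)-3-methylhex-2-en-1-ol, via alkenyldimethylalane 2 (not isolated), via lithium alanate 3 (not isolated)
Conditions: AlMe3, Cp2ZrCl2 (cat.), CH2Cl2, 0 °C to rt; n-BuLi, THF, −78 °C; (CH2O)n, rt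
Reagents that add atoms: trimethylaluminium C[Al](C)C; paraformaldehyde (as formaldehyde) C=O
Why: Negishi zirconium-catalysed carboalumination adds CH3 and Al syn across the terminal alkyne (CH3 to the inner carbon) and the alanate is hydroxymethylated with retention, so the C12=C13 alkene should be E.

Step 2
Reactants: 4 (E)-6-(tert-butyldimethylsilyloxy)-3-methylhex-2-en-1-ol
Product: 5 (E)-6-(tert-butyldimethylsilyloxy)-3-methylhex-2-enal
Conditions: PhI(OAc)2, TEMPO (cat.), CH2Cl2, rt
Reagents that add atoms: none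
Why: Oxoammonium (TEMPO/PhI(OAc)2) oxidation of a primary allylic alcohol stops at the enal and should leave the silyl ether and the alkene geometry untouched.

Step 3
Reactants: 6 hexa-1,5-diyne
Product: 9 (E)-4-methyloct-3-en-7-yn-1-ol, via alkenyldimethylalane 7 (not isolated), via lithium alanate 8 (not isolated)
Conditions: 6 (3 equiv), AlMe3 (1 equiv), Cp2ZrCl2 (cat.), CH2Cl2, 0 °C to rt; excess 6 distilled off; n-BuLi, THF, −78 °C; ethylene oxide, −78 to 0 °C
Reagents that add atoms: trimethylaluminium C[Al](C)C; ethylene oxide C1CO1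
Why: Negishi carboalumination of one alkyne of the diyne (used in excess to favour mono-addition) followed by ring opening of ethylene oxide by the alkenyl alanate with retention should give the E homoallylic alcohol, ate formation being faster than deprotonation of the remaining alkyne C–H.

Step 4
Reactants: 9 (E)-4-methyloct-3-en-7-yn-1-ol
Product: 10 (E)-8-bromo-5-methyloct-5-en-1-yne
Conditions: CBr4, PPh3, CH2Cl2, 0 °C
Reagents that add atoms: carbon tetrabromide BrC(Br)(Br)Br
Why: Appel bromination of a primary alcohol proceeds by SN2 on the alkoxyphosphonium salt and should not touch the alkyne or the alkene.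

Step 5
Reactants: 10 (E)-8-bromo-5-methyloct-5-en-1-yne
Product: 12 methyl (E)-9-bromo-6-methylnon-6-en-2-ynoate, via lithium acetylide 11 (not isolated)
Conditions: n-BuLi, THF, −78 °C; ClCO2CH3, −78 to 0 °C
Reagents that add atoms: methyl chloroformate COC(=O)Cl
Why: Deprotonation of the terminal alkyne is far faster than attack on the primary bromide at −78 °C, and acylation of the acetylide with the chloroformate gives the ynoate.

Step 6
Reactants: 12 methyl (E)-9-bromo-6-methylnon-6-en-2-ynoate
Product: 14 methyl (2Z,6E)-9-bromo-6-methyl-2-[(4,4,5,5-tetramethyl-1,3,2-dioxaborolan-2-yl)methyl]nona-2,6-dienoate, via vinylalane 13 (not isolated)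
Conditions: i-Bu2AlH, HMPA, THF, 0 °C; ICH2B(pin), 0 °C to rt
Reagents that add atoms: 2-(iodomethyl)-4,4,5,5-tetramethyl-1,3,2-dioxaborolane ICB1OC(C)(C)C(C)(C)O1
Why: Syn hydroalumination of the ynoate (hydride to the β-carbon, i-Bu2AlH–HMPA) and borylmethylation of the α-alumino acrylate through a boron ate complex and 1,2-shift with retention should place the C2 chain cis to the ester and trans to CH2B, the geometry needed for an anti allylboration.

Step 7
Reactants: 15 2-(diethoxyphosphoryl)acetic acid
Product: 16 2-(trimethylsilyl)ethyl 2-(diethoxyphosphoryl)acetate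
Conditions: 2-(trimethylsilyl)ethanol, DCC, DMAP (cat.), CH2Cl2, 0 °C to rt
Reagents that add atoms: 2-(trimethylsilyl)ethanol C[Si](C)(C)CCO
Why: Steglich esterification gives a phosphonoacetate whose ester can later be removed by fluoride together with the silyl ether.

Step 8
Reactants: 16 2-(trimethylsilyl)ethyl 2-(diethoxyphosphoryl)acetate; 14 methyl (2Z,6E)-9-bromo-6-methyl-2-[(4,4,5,5-tetramethyl-1,3,2-dioxaborolan-2-yl)methyl]nona-2,6-dienoate
Product: 18 1-methyl 11-[2-(trimethylsilyl)ethyl] (2Z,6E)-10-(diethoxyphosphoryl)-6-methyl-2-[(4,4,5,5-tetramethyl-1,3,2-dioxaborolan-2-yl)methyl]undeca-2,6-dienedioate (both epimers at the phosphonate carbon), via sodium enolate 17 (not isolated)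
Conditions: 16, NaH (1.0 equiv), THF, 0 °C; then 14, NaI (cat.), DMF, rt
Reagents that add atoms: none
Why: SN2 alkylation of the stabilised phosphonoacetate enolate by the primary homoallylic bromide should outrun Michael addition to the hindered trisubstituted enoate and attack at the pinacol boronate, which a soft enolate without excess hydride should not disturb.

Step 9
Reactants: 18 1-methyl 11-[2-(trimethylsilyl)ethyl] (2Z,6E)-10-(diethoxyphosphoryl)-6-methyl-2-[(4,4,5,5-tetramethyl-1,3,2-dioxaborolan-2-yl)methyl]undeca-2,6-dienedioate; 5 (E)-6-(tert-butyldimethylsilyloxy)-3-methylhex-2-enal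
Product: 20 2-(trimethylsilyl)ethyl (E)-8-[(2S,3R)-2-[(E)-5-(tert-butyldimethylsilyloxy)-2-methylpent-1-en-1-yl]-4-methylidene-5-oxooxolan-3-yl]-2-(diethoxyphosphoryl)-6-methyloct-5-enoate, via pinacol borate 19 (not isolated)
Conditions: (R)-TRIP [(R)-3,3'-bis(2,4,6-triisopropylphenyl)-1,1'-binaphthyl-2,2'-diyl hydrogen phosphate] (10 mol %), 4 Å molecular sieves, toluene, −30 °C to rt; then PPTS (cat.), rt
Reagents that add atoms: none
Why: Chiral-phosphoric-acid-catalysed allylboration through a closed chair transition state puts the C2 chain (trans to CH2B) equatorial and so gives the anti C1/C14 adduct, the acid bound to the boronate oxygen selects the aldehyde face (14S, hence 1R), and the borate then acylates itself with the methyl ester to the trans α-methylene lactone.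

Step 10
Reactants: 20 2-(trimethylsilyl)ethyl (E)-8-[(2S,3R)-2-[(E)-5-(tert-butyldimethylsilyloxy)-2-methylpent-1-en-1-yl]-4-methylidene-5-oxooxolan-3-yl]-2-(diethoxyphosphoryl)-6-methyloct-5-enoate
Product: 21 (E)-2-(diethoxyphosphoryl)-8-[(2S,3R)-2-[(E)-5-hydroxy-2-methylpent-1-en-1-yl]-4-methylidene-5-oxooxolan-3-yl]-6-methyloct-5-enoic acid
Conditions: n-Bu4NF, AcOH, THF, 0 °C to rt
Reagents that add atoms: none
Why: Fluoride removes the silyl ether and fragments the 2-(trimethylsilyl)ethyl ester (loss of ethene), and the acetic acid buffer should protect the α-methylene lactone from basic fluoride.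

Step 11
Reactants: 21 (E)-2-(diethoxyphosphoryl)-8-[(2S,3R)-2-[(E)-5-hydroxy-2-methylpent-1-en-1-yl]-4-methylidene-5-oxooxolan-3-yl]-6-methyloct-5-enoic acid
Product: 22 (E)-2-(diethoxyphosphoryl)-6-methyl-8-[(2S,3R)-4-methylidene-2-[(E)-2-methyl-5-oxopent-1-en-1-yl]-5-oxooxolan-3-yl]oct-5-enoic acid
Conditions: PhI(OAc)2, TEMPO (cat.), CH2Cl2, rt
Reagents that add atoms: none
Why: TEMPO/PhI(OAc)2 oxidation takes a primary alcohol to the aldehyde under acidic, base-free conditions, so the free phosphono acid cannot start an olefination.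

Step 12
Reactants: 22 (E)-2-(diethoxyphosphoryl)-6-methyl-8-[(2S,3R)-4-methylidene-2-[(E)-2-methyl-5-oxopent-1-en-1-yl]-5-oxooxolan-3-yl]oct-5-enoic acid
Product: 23 (E)-8-[(2S,3R)-2-[(1E,4S)-4-chloro-2-methyl-5-oxopent-1-en-1-yl]-4-methylidene-5-oxooxolan-3-yl]-2-(diethoxyphosphoryl)-6-methyloct-5-enoic acid (used crude)
Conditions: 2,3,4,5,6,6-hexachlorocyclohexa-2,4-dien-1-one, (5S)-5-benzyl-2,2,3-trimethylimidazolidin-4-one·CF3CO2H (10 mol %), acetone, −30 °C
Reagents that add atoms: 2,3,4,5,6,6-hexachlorocyclohexa-2,4-dien-1-one O=C1C(Cl)=C(Cl)C(Cl)=C(Cl)C1(Cl)Cl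
Why: Enamine-catalysed α-chlorination of the aldehyde is catalyst-controlled, so the shielded enamine face should set C10 as S whatever the remote centres, and the quinone-type chlorine source and hindered amine should spare the alkenes and the α-methylene lactone.

Step 13
Reactants: 23 (E)-8-[(2S,3R)-2-[(1E,4S)-4-chloro-2-methyl-5-oxopent-1-en-1-yl]-4-methylidene-5-oxooxolan-3-yl]-2-(diethoxyphosphoryl)-6-methyloct-5-enoic acid
Product: 26 ovatodiolide, via caesium carboxylate 24 (not isolated), via macrolactone 25 (not isolated)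
Conditions: Cs2CO3 (3 equiv), DMF, 23 added over 12 h (final 1 mM), rt
Reagents that add atoms: none
Why: Cs2CO3 turns 23 into the caesium carboxylate 24, whose oxygen displaces the chloride at C10 by intramolecular SN2 with inversion (15-exo-tet macrolactonisation of the Kellogg type) to give 25; only now, as a phosphonoacetate ester, is C8–H acidic enough for carbonate, so the C8 carbanion adds to the adjacent C9 aldehyde and diethyl phosphate is lost (intramolecular Horner–Wadsworth–Emmons olefination). The closest known reaction type is the butenolide synthesis from α-halo carbonyl compounds and salts of phosphonoacetic acid, here run within one chain. Ring B closes 5-exo-trig at C9, and the same C8–C9 bond closes the 14-membered carbocycle (14-exo-trig, transannular within the 15-membered lactone), so the macrolactone contracts to carbocycle plus butenolide. C10 (R) comes from inversion of the catalyst-set (S)-chloride, and the C8=C9 bond can only be cis inside the five-membered ring. The step needs O-alkylation before olefination and an intact C10: the first is secured by the pKa gap (carbonate forms the carboxylate but not the carboxylate–phosphonate dianion), the second by high dilution, a weak heterogeneous base and the absence of added halide.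

Step 14
Reactants: 26 ovatodiolide
Product: 27 4-methylene-5β-hydroperoxyovatodiolide
Conditions: O2, visible light, 5,10,15,20-tetraphenylporphyrin (cat.), CH2Cl2, −20 °C
Reagents that add atoms: dioxygen O=O
Why: In the Schenck ene reaction singlet oxygen should attack only the electron-rich isolated C4=C5 alkene, bond to C5 and take hydrogen from the C18 methyl group on the disubstituted side (cis effect), and approach from the exposed outer face of the macrocycle should give the 5R hydroperoxide.

**Compound list**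

1 | tert-butyldimethyl(pent-4-yn-1-yloxy)silane | C#CCCCO[Si](C)(C)C(C)(C)C | starting material
2 | (E)-[5-(tert-butyldimethylsilyloxy)-2-methylpent-1-en-1-yl]dimethylalane | C[Al](C)/C=C(\C)CCCO[Si](C)(C)C(C)(C)C | intermediate
3 | lithium butyl[(E)-5-(tert-butyldimethylsilyloxy)-2-methylpent-1-en-1-yl]dimethylaluminate | [Li+].CCCC[Al-](C)(C)/C=C(\C)CCCO[Si](C)(C)C(C)(C)C | intermediate
4 | (E)-6-(tert-butyldimethylsilyloxy)-3-methylhex-2-en-1-ol | OC/C=C(\C)CCCO[Si](C)(C)C(C)(C)C | intermediate
5 | (E)-6-(tert-butyldimethylsilyloxy)-3-methylhex-2-enal | O=C/C=C(\C)CCCO[Si](C)(C)C(C)(C)C | intermediate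
6 | hexa-1,5-diyne | C#CCCC#C | starting material
7 | (E)-dimethyl(2-methylhex-1-en-5-yn-1-yl)alane | C[Al](C)/C=C(\C)CCC#C | intermediate
8 | lithium butyldimethyl[(E)-2-methylhex-1-en-5-yn-1-yl]aluminate | [Li+].CCCC[Al-](C)(C)/C=C(\C)CCC#C | intermediate
9 | (E)-4-methyloct-3-en-7-yn-1-ol | OCC/C=C(\C)CCC#C | intermediate
10 | (E)-8-bromo-5-methyloct-5-en-1-yne | BrCC/C=C(\C)CCC#C | intermediate
11 | lithium (E)-8-bromo-5-methyloct-5-en-1-yn-1-ide | [Li+].[C-]#CCC/C(C)=C/CCBr | intermediate
12 | methyl (E)-9-bromo-6-methylnon-6-en-2-ynoate | COC(=O)C#CCC/C(C)=C/CCBr | intermediate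
13 | methyl (2E,6E)-9-bromo-2-(diisobutylalumanyl)-6-methylnona-2,6-dienoate (Al cis to H-3) | COC(=O)/C([Al](CC(C)C)CC(C)C)=C\CC/C(C)=C/CCBr | intermediate
14 | methyl (2Z,6E)-9-bromo-6-methyl-2-[(4,4,5,5-tetramethyl-1,3,2-dioxaborolan-2-yl)methyl]nona-2,6-dienoate | COC(=O)/C(CB1OC(C)(C)C(C)(C)O1)=C\CC/C(C)=C/CCBr | intermediate
15 | 2-(diethoxyphosphoryl)acetic acid | CCOP(=O)(CC(=O)O)OCC | starting material
16 | 2-(trimethylsilyl)ethyl 2-(diethoxyphosphoryl)acetate | CCOP(=O)(CC(=O)OCC[Si](C)(C)C)OCC | intermediate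
17 | sodium enolate of 16 | [Na+].CCOP(=O)(OCC)[CH-]C(=O)OCC[Si](C)(C)C | intermediate
18 | 1-methyl 11-[2-(trimethylsilyl)ethyl] (2Z,6E)-10-(diethoxyphosphoryl)-6-methyl-2-[(4,4,5,5-tetramethyl-1,3,2-dioxaborolan-2-yl)methyl]undeca-2,6-dienedioate (C10 epimers) | COC(=O)/C(CB1OC(C)(C)C(C)(C)O1)=C\CC/C(C)=C/CCC(C(=O)OCC[Si](C)(C)C)P(=O)(OCC)OCC | intermediate
19 | pinacol borate of the anti (1R,14S) homoallylic alcohol, methyl ester still open | C=C(C(=O)OC)[C@@H](CC/C(C)=C/CCC(C(=O)OCC[Si](C)(C)C)P(=O)(OCC)OCC)[C@@H](OB1OC(C)(C)C(C)(C)O1)/C=C(\C)CCCO[Si](C)(C)C(C)(C)C | intermediate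
20 | 2-(trimethylsilyl)ethyl (E)-8-[(2S,3R)-2-[(E)-5-(tert-butyldimethylsilyloxy)-2-methylpent-1-en-1-yl]-4-methylidene-5-oxooxolan-3-yl]-2-(diethoxyphosphoryl)-6-methyloct-5-enoate (trans lactone, ring A) | C=C1C(=O)O[C@@H](/C=C(\C)CCCO[Si](C)(C)C(C)(C)C)[C@@H]1CC/C(C)=C/CCC(C(=O)OCC[Si](C)(C)C)P(=O)(OCC)OCC | intermediate
21 | (E)-2-(diethoxyphosphoryl)-8-[(2S,3R)-2-[(E)-5-hydroxy-2-methylpent-1-en-1-yl]-4-methylidene-5-oxooxolan-3-yl]-6-methyloct-5-enoic acid | C=C1C(=O)O[C@@H](/C=C(\C)CCCO)[C@@H]1CC/C(C)=C/CCC(C(=O)O)P(=O)(OCC)OCC | intermediate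
22 | (E)-2-(diethoxyphosphoryl)-6-methyl-8-[(2S,3R)-4-methylidene-2-[(E)-2-methyl-5-oxopent-1-en-1-yl]-5-oxooxolan-3-yl]oct-5-enoic acid | C=C1C(=O)O[C@@H](/C=C(\C)CCC=O)[C@@H]1CC/C(C)=C/CCC(C(=O)O)P(=O)(OCC)OCC | intermediate
23 | (E)-8-[(2S,3R)-2-[(1E,4S)-4-chloro-2-methyl-5-oxopent-1-en-1-yl]-4-methylidene-5-oxooxolan-3-yl]-2-(diethoxyphosphoryl)-6-methyloct-5-enoic acid | C=C1C(=O)O[C@@H](/C=C(\C)C[C@H](Cl)C=O)[C@@H]1CC/C(C)=C/CCC(C(=O)O)P(=O)(OCC)OCC | intermediate
24 | caesium carboxylate of 23 | [Cs+].C=C1C(=O)O[C@@H](/C=C(\C)C[C@H](Cl)C=O)[C@@H]1CC/C(C)=C/CCC(C(=O)[O-])P(=O)(OCC)OCC | intermediate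
25 | 15-membered macrolactone (O–C10 closed, 10R) carrying the C9 aldehyde and the C8 diethyl phosphonate, fused to ring A | C=C1C(=O)O[C@H]2/C=C(\C)C[C@H](C=O)OC(=O)C(P(=O)(OCC)OCC)CC/C=C(\C)CC[C@H]12 | intermediate
26 | ovatodiolide (1R,10R,14S; 4E,12E) | C=C1C(=O)O[C@H]2/C=C(\C)C[C@@H]3C=C(CC/C=C(\C)CC[C@H]12)C(=O)O3 | intermediate
27 | 4-methylene-5β-hydroperoxyovatodiolide (1R,5R,10R,14S) | C=C1C(=O)O[C@H]2/C=C(\C)C[C@@H]3C=C(CC[C@@H](OO)C(=C)CC[C@H]12)C(=O)O3 | target

**Count**

Total: 14 steps. Longest linear sequence: 11 steps (steps 3–6 and 8–14, from hexa-1,5-diyne).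

**Steps most likely to fail**

Step 13. What may go wrong: intermolecular O-alkylation (oligomers) competing with the 15-membered ring closure, and loss of configuration at C10 by enolisation of the α-chloro aldehyde before ring closure or of the butenolide after it. The fallback forms the ester by acyl–oxygen instead of alkyl–oxygen bond formation and sets out from 22. L-Proline-catalysed α-aminoxylation with nitrosobenzene and NaBH4 reduction in the same flask should give the (10R) O-anilino diol acid F1. Cleavage of the N–O bond (CuSO4 cat., MeOH) gives the 9,10-diol acid F2, and TBSCl/imidazole protects the primary hydroxyl to give the 9-O-silyl diol acid F3. Yamaguchi macrolactonisation (2,4,6-trichlorobenzoyl chloride, Et3N; DMAP, toluene, high dilution) at the C10 hydroxyl, with retention, gives the silyloxymethyl macrolactone F4. HF·pyridine frees the macrolactone alcohol F5, and Dess–Martin oxidation comes back to the route at 25, which LiCl/DBU (Masamune–Roush conditions) takes to 26.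

Step 9. What may go wrong: the ester-deactivated allylboronate may react too slowly under the weak Brønsted acid, so that an uncatalysed, racemic background reaction or poor facial discrimination erodes the enantiomeric purity of ring A. The fallback moves the control from the catalyst to a covalently bound auxiliary and sets out from 10. Acylation of its lithium acetylide with 8-phenylmenthyl chloroformate (one enantiomer, whichever matches the 14S series) gives the 8-phenylmenthyl ynoate F6. Hydroalumination/borylmethylation as in step 6 gives the 8-phenylmenthyl allylboronate F7, and alkylation with 17 as in step 8 gives the 8-phenylmenthyl phosphonate boronate F8. Sc(OTf)3-catalysed allylboration of 5 with F8 and lactonisation expel the auxiliary alcohol and come back to the route at 20.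

Step 14. What may go wrong: hydrogen abstraction from the ring methylene C6 (giving the tertiary C4 hydroperoxide with a shifted ring alkene) instead of from the methyl group, or approach of singlet oxygen from the inner face. The fallback builds the C5–O bond by epoxidation and substitution and sets out from 26. mCPBA (1 equiv, CH2Cl2, 0 °C) should epoxidise only the isolated alkene from its exposed face to give the 4,5-epoxide F9. Cp2TiCl (trivalent titanium, from Cp2TiCl2 and Mn, THF) opens it to the C4 radical and, by hydrogen loss from the methyl group, gives the 5-hydroxy-4-methylene compound F10 with the C5–O bond retained. CBr4/PPh3 gives with inversion the (5S)-allylic bromide F11, and silver-assisted perhydrolysis (AgOCOCF3, anhydrous H2O2, Et2O, 0 °C), expected to go mainly with inversion, comes back to the route at 27.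

**Further compounds**

F1 | step 13 | O-anilino diol acid, (10R)-10-(phenylaminooxy)-9-hydroxy analogue of 22 | C=C1C(=O)O[C@@H](/C=C(\C)C[C@H](CO)ONc2ccccc2)[C@@H]1CC/C(C)=C/CCC(C(=O)O)P(=O)(OCC)OCC
F2 | step 13 | (10R)-9,10-diol acid | C=C1C(=O)O[C@@H](/C=C(\C)C[C@H](CO)O)[C@@H]1CC/C(C)=C/CCC(C(=O)O)P(=O)(OCC)OCC
F3 | step 13 | (10R)-9-O-(tert-butyldimethylsilyl) diol acid | C=C1C(=O)O[C@@H](/C=C(\C)C[C@H](CO[Si](C)(C)C(C)(C)C)O)[C@@H]1CC/C(C)=C/CCC(C(=O)O)P(=O)(OCC)OCC
F4 | step 13 | 15-membered macrolactone with CH2OTBS on C10 | C=C1C(=O)O[C@H]2/C=C(\C)C[C@H](CO[Si](C)(C)C(C)(C)C)OC(=O)C(P(=O)(OCC)OCC)CC/C=C(\C)CC[C@H]12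
F5 | step 13 | 15-membered macrolactone with CH2OH on C10 | C=C1C(=O)O[C@H]2/C=C(\C)C[C@H](CO)OC(=O)C(P(=O)(OCC)OCC)CC/C=C(\C)CC[C@H]12
F6 | step 9 | 8-phenylmenthyl (E)-9-bromo-6-methylnon-6-en-2-ynoate (configuration of the auxiliary not encoded in the SMILES of F6–F8) | CC1CCC(C(C1)OC(=O)C#CCC/C(C)=C/CCBr)C(C)(C)c1ccccc1
F7 | step 9 | 8-phenylmenthyl (2Z,6E)-9-bromo-6-methyl-2-[(4,4,5,5-tetramethyl-1,3,2-dioxaborolan-2-yl)methyl]nona-2,6-dienoate | CC1CCC(C(C1)OC(=O)/C(CB2OC(C)(C)C(C)(C)O2)=C\CC/C(C)=C/CCBr)C(C)(C)c1ccccc1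
F8 | step 9 | 8-phenylmenthyl ester analogue of 18 | CC1CCC(C(C1)OC(=O)/C(CB2OC(C)(C)C(C)(C)O2)=C\CC/C(C)=C/CCC(C(=O)OCC[Si](C)(C)C)P(=O)(OCC)OCC)C(C)(C)c1ccccc1
F9 | step 14 | trans-4,5-epoxide of ovatodiolide (C5–O on the face of the hydroperoxide in 27) | C=C1C(=O)O[C@H]2/C=C(\C)C[C@@H]3C=C(CC[C@H]4O[C@]4(C)CC[C@H]12)C(=O)O3
F10 | step 14 | (5R)-5-hydroxy-4-methylene analogue of 27 | C=C1C(=O)O[C@H]2/C=C(\C)C[C@@H]3C=C(CC[C@@H](O)C(=C)CC[C@H]12)C(=O)O3
F11 | step 14 | (5S)-5-bromo-4-methylene analogue of 27 | C=C1C(=O)O[C@H]2/C=C(\C)C[C@@H]3C=C(CC[C@H](Br)C(=C)CC[C@H]12)C(=O)O3
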